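The plan cuts the O–C6 bond of the 1,2-dioxane (ring atoms O, O, C3, C4, C5, C6; atoms are counted from the ester carbon, C1, to the alkene, C17=C18). C6 is a fully substituted ring carbon. Its methyl and C7 methylene arms are too similar for C3 to tell apart, so its configuration is stored in an epoxide and transferred by substitution. In one operation the C3 hydroperoxide opens a C6–C7 epoxide at C6 with inversion. The ring closes, C6 is set, and C7–OH is released as the handle for the chain. The precursor is an open-chain C1 silyl ether bearing the C2 methyl, the (3S)-hydroperoxide and the (6R)-2,2-disubstituted epoxide.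

Key step: step 10

Assumption: lactone 19 and (R)-linalool 27 are bought in high enantiomeric purity; the facial sense of the phosphoric acid in step 4 is taken from its behaviour with simple aldehydes; target numbering C1–C18 is used for every fragment.

C1–C7 dioxane aldehyde (steps 1–11)

Step 1
Reactants: 1 (S)-2-methylglycidol; 2 allylmagnesium bromide
Product: 3 (2R)-2-methylhex-5-ene-1,2-diol
Conditions: 2 (3 equiv), CuI (10 mol%), THF, −30 to 0 °C
Reagents that add atoms: allylmagnesium bromide, C=CC[Mg]Br
Why: Copper-catalysed Grignard opening of an epoxide occurs at the unsubstituted ring carbon, so the C6–O bond of 1 is never broken and its configuration passes into 3 (the descriptor changes only through the priority rules).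

Step 2
Reactants: 3 (2R)-2-methylhex-5-ene-1,2-diol
Product: 4 (4R)-4-(but-3-enyl)-2,2,4-trimethyl-1,3-dioxolane
Conditions: Me2C(OMe)2, PPTS (cat.), CH2Cl2, rt
Reagents that add atoms: 2,2-dimethoxypropane, COC(C)(C)OC
Why: Acid-catalysed transketalisation ties the primary and tertiary hydroxyls into a dioxolane, which prevents lactol formation once C3 becomes an aldehyde.

Step 3
Reactants: 4 (4R)-4-(but-3-enyl)-2,2,4-trimethyl-1,3-dioxolane
Product: 6 3-[(4R)-2,2,4-trimethyl-1,3-dioxolan-4-yl]propanal, via secondary ozonide 5 (not isolated)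
Conditions: O3, CH2Cl2, −78 °C; then Me2S, −78 °C to rt
Reagents that add atoms: ozone, [O-][O+]=O
Why: Ozonolysis with reductive work-up cleaves the only alkene, leaves the ketal and C6 untouched, and makes C3 the aldehyde carbon.

Step 4
Reactants: 6 3-[(4R)-2,2,4-trimethyl-1,3-dioxolan-4-yl]propanal; 7 (E)-crotylboronic acid pinacol ester
Product: 9 (3S,4R)-3-methyl-6-[(4R)-2,2,4-trimethyl-1,3-dioxolan-4-yl]hex-1-en-4-ol (2,3-anti; 2S,3R,6R in target numbering), via pinacol borate ester 8 (not isolated)
Conditions: 7 (1.3 equiv), (S)-TRIP [(S)-3,3'-bis(2,4,6-triisopropylphenyl)-1,1'-binaphthyl-2,2'-diyl hydrogen phosphate, 5 mol%], 4 Å MS, toluene, −30 °C; aqueous work-up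
Reagents that add atoms: (E)-crotylboronic acid pinacol ester, C/C=C/CB1OC(C)(C)C(C)(C)O1
Why: Chiral-phosphoric-acid-catalysed crotylboration runs through a closed chair transition state, so the E-boronate gives the 2,3-anti product, and the (S)-acid, whose mirror image steers allylboronates to the Re face of aldehydes, should direct attack to the Si face and set (2S,3R) independently of the remote C6 centre.

Step 5
Reactants: 9 anti homoallylic alcohol
Product: 11 (2S,3R)-2-methyl-5-[(4R)-2,2,4-trimethyl-1,3-dioxolan-4-yl]pentane-1,3-diol, via secondary ozonide 10 (not isolated)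
Conditions: O3, CH2Cl2, −78 °C; then NaBH4, MeOH, −78 to 0 °C
Reagents that add atoms: ozone, [O-][O+]=O
Why: Ozonolysis followed by borohydride reduction in the same flask trims the vinyl group to the C1 carbinol without letting the epimerisable beta-hydroxy aldehyde accumulate.

Step 6
Reactants: 11 1,3-diol
Product: 12 C1 tert-butyldiphenylsilyl ether of 11 (2S,3R,6R)
Conditions: TBDPSCl (1.05 equiv), imidazole, CH2Cl2, 0 °C
Reagents that add atoms: tert-butyldiphenylsilyl chloride, CC(C)(C)[Si](Cl)(c1ccccc1)c1ccccc1
Why: Silylation with a bulky chlorosilane distinguishes the primary C1 hydroxyl from the secondary C3 hydroxyl on steric grounds.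

Step 7
Reactants: 12 silyl ether acetonide
Product: 13 (2R,5R,6S)-7-(tert-butyldiphenylsilyloxy)-2,6-dimethylheptane-1,2,5-triol (2S,3R,6R in target numbering)
Conditions: AcOH–H2O 4:1, 35 °C
Reagents that add atoms: none
Why: Mild aqueous acid hydrolyses the terminal dioxolane, whereas the tert-butyldiphenylsilyl ether is stable to acetic acid.

Step 8
Reactants: 13 triol
Product: 15 (2S,3R)-1-(tert-butyldiphenylsilyloxy)-2-methyl-5-[(2R)-2-methyloxiran-2-yl]pentan-3-yl methanesulfonate, via bis-mesylate 14 (not isolated)
Conditions: MsCl (2.4 equiv), Et3N, CH2Cl2, −20 to 0 °C; crude 14, K2CO3, MeOH, 0 °C to rt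
Reagents that add atoms: methanesulfonyl chloride, CS(=O)(=O)Cl
Why: Mesylation takes the primary C7 and secondary C3 hydroxyls but not the tertiary C6 hydroxyl, and carbonate then triggers a Williamson-type 3-exo-tet closure of the C6 oxygen onto C7, which should be far faster than 5-exo attack on the hindered C3 mesylate and keeps the C6–O bond.

Step 9
Reactants: 15 epoxy mesylate
Product: 16 tert-butyl{[(2S,3S)-3-hydroperoxy-2-methyl-5-[(2R)-2-methyloxiran-2-yl]pentyl]oxy}diphenylsilane
Conditions: 50% aq H2O2 (20 equiv), KOH (3 equiv), MeOH–THF, 0 °C to rt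
Reagents that add atoms: hydrogen peroxide, OO
Why: Displacement of a secondary sulfonate by hydroperoxide anion is the classical SN2 route to secondary alkyl hydroperoxides, so C3 is inverted from R to S; the low basicity of the anion limits elimination, and the large excess of H2O2 keeps the product protonated, which holds back dialkyl peroxide formation and premature ring closure.

Step 10
Reactants: 16 3-hydroperoxy 6,7-epoxide
Product: 17 6-(hydroxymethyl)-6-methyl-1,2-dioxane with the 1-(tert-butyldiphenylsilyloxy)propan-2-yl group on C3 (2S,3S,6S)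
Conditions: (+)-camphor-10-sulfonic acid (10 mol%), CH2Cl2 (0.01 M), −20 to 0 °C
Reagents that add atoms: none
Why: The sulfonic acid binds the epoxide oxygen, the C6–O bond lengthens, and the terminal oxygen of the C3 hydroperoxide attacks C6 from the side opposite the departing oxygen, so the O–C6 bond forms while the O–O bond stays intact. The closest known reaction type is the acid-promoted intramolecular opening of epoxides and oxetanes by hydroperoxides to give 1,2-dioxolanes and 1,2-dioxanes, the peroxide counterpart of the exo cyclisation of epoxy alcohols. The 1,2-dioxane (O, O, C3, C4, C5, C6) closes in the 6-exo-tet mode, with the breaking C6–O bond outside the new ring. The one new stereocentre, C6, is controlled by the epoxide configuration alone: backside attack turns the (6R)-epoxide carbon inherited from 1 into the ring carbon of 17 with the spatial arrangement of the target, and C2 and C3 are spectators. The step needs attack at C6 rather than C7 and substitution without a free cation; the exo preference and the better charge stabilisation at the tertiary carbon both favour C6, whereas the 7-endo path has neither advantage, and a catalytic, weakly ionising acid in cold dilute CH2Cl2 should keep the opening concerted and hold back hydride shift and intermolecular opening.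

Step 11
Reactants: 17 dioxane carbinol
Product: 18 C7 aldehyde of the dioxane (2S,3S,6S)
Conditions: Dess–Martin periodinane, CH2Cl2, 0 °C to rt
Reagents that add atoms: none
Why: Dess–Martin oxidation works on neopentyl-type carbinols under near-neutral conditions that leave peroxides alone, and the formyl group ends up on a fully substituted carbon, which rules out enolisation and beta-elimination of the O–O unit.

C8–C11 linker (steps 12–14)

Step 12
Reactants: 19 (S)-alpha-methyl-gamma-butyrolactone
Product: 20 (2S)-4-hydroxy-N-methoxy-N,2-dimethylbutanamide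
Conditions: MeONHMe·HCl, AlMe3, CH2Cl2, 0 °C to rt
Reagents that add atoms: N,O-dimethylhydroxylamine hydrochloride, CNOC.Cl
Why: Aluminium-amide aminolysis of a lactone gives the open hydroxy Weinreb amide without touching the alpha stereocentre, which becomes C10.

Step 13
Reactants: 20 hydroxy Weinreb amide
Product: 21 (2S)-N-methoxy-N,2-dimethyl-4-[(1-phenyl-1H-tetrazol-5-yl)sulfanyl]butanamide
Conditions: 1-phenyl-1H-tetrazole-5-thiol, PPh3, DIAD, THF, 0 °C to rt
Reagents that add atoms: 1-phenyl-1H-tetrazole-5-thiol, Sc1nnnn1-c1ccccc1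
Why: Mitsunobu thioetherification converts the primary C8 hydroxyl into the tetrazolyl sulfide before the hydroxy amide can relactonise.

Step 14
Reactants: 21 sulfide
Product: 22 (2S)-N-methoxy-N,2-dimethyl-4-[(1-phenyl-1H-tetrazol-5-yl)sulfonyl]butanamide
Conditions: (NH4)6Mo7O24·4H2O (10 mol%), 30% aq H2O2, EtOH, 0 °C to rt
Reagents that add atoms: hydrogen peroxide, OO
Why: Molybdate-catalysed peroxide oxidation takes the sulfide to the sulfone and does not affect the amide.

C1–C11 aldehyde (steps 15–17)

Step 15
Reactants: 22 linker sulfone; 18 C7 aldehyde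
Product: 24 (E)-C7=C8 alkene carrying the C11 Weinreb amide (2S,3S,6S,10S), via potassiated sulfone 23 (not isolated)
Conditions: KN(SiMe3)2 (1.05 equiv), THF, −78 °C, 20 min; then 18, −78 °C to rt
Reagents that add atoms: none
Why: Julia–Kocienski olefination joins C8 to the non-enolisable aldehyde by addition, Smiles rearrangement and loss of SO2 and tetrazolone; the stabilised carbanion should be too weak a nucleophile at −78 °C to attack the O–O bond, and the alkene geometry is of no consequence.

Step 16
Reactants: 24 C7=C8 alkene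
Product: 25 saturated C1–C11 Weinreb amide (2S,3S,6R,10S)
Conditions: 2-nitrobenzenesulfonylhydrazide (excess, portions), Et3N, CH2Cl2, rt
Reagents that add atoms: none
Why: Diimide delivers hydrogen to C=C bonds in a concerted way and spares O–O bonds, and because no other alkene is present yet, the hindered C7=C8 bond next to the quaternary C6 can be forced to completion with excess reagent.

Step 17
Reactants: 25 Weinreb amide
Product: 26 C11 aldehyde (2S,3S,6R,10S)
Conditions: i-Bu2AlH (1.3 equiv), THF, −78 °C; aq potassium sodium tartrate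
Reagents that add atoms: none
Why: Hydride addition to a Weinreb amide stops at the chelated tetrahedral intermediate, which releases the aldehyde only on work-up, and dialkyl peroxides tolerate i-Bu2AlH for the short time needed at −78 °C.

C12–C18 sulfone (steps 18–23)

Step 18
Reactants: 27 (R)-linalool
Product: 29 (3R)-3,7-dimethyloct-6-ene-1,3-diol, via B-alkyl-9-BBN adduct 28 (not isolated)
Conditions: 9-BBN, THF, 0 °C to rt; then NaOH, 30% aq H2O2, 0 °C
Reagents that add atoms: hydrogen peroxide, OO
Why: Hydroboration–oxidation with the bulky 9-BBN selects the monosubstituted vinyl group over the trisubstituted alkene and puts the hydroxyl on the terminal carbon C12 without touching C14.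

Step 19
Reactants: 29 1,3-diol
Product: 31 (2R)-2-methyl-2-(4-methylpent-3-enyl)oxetane, via primary tosylate 30 (not isolated)
Conditions: n-BuLi (1.0 equiv), THF, 0 °C; TsCl (1.0 equiv); then n-BuLi (1.1 equiv), 0 to 60 °C
Reagents that add atoms: none
Why: Selective tosylation of the primary alkoxide followed by intramolecular Williamson etherification (4-exo-tet) by the tertiary alkoxide closes the oxetane with the C14–O bond retained.

Step 20
Reactants: 31 oxetane
Product: 32 (3S)-3-hydroperoxy-3,7-dimethyloct-6-en-1-ol
Conditions: anhydrous H2O2 in Et2O (10 equiv), Me3SiOTf (0.2 equiv), Et2O, −78 to −20 °C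
Reagents that add atoms: hydrogen peroxide, OO
Why: Lewis-acid-promoted perhydrolysis of 2,2-disubstituted oxetanes is a known strain-release substitution in which H2O2 attacks the tertiary carbon from the back, so C14 is inverted into the arrangement of the target and C12 is released as a primary alcohol.

Step 21
Reactants: 32 hydroperoxy alcohol
Product: 34 (3S)-3-[(2-methoxypropan-2-yl)peroxy]-3,7-dimethyloct-6-en-1-ol, via bis-ketal 33 (not isolated)
Conditions: 2-methoxypropene (5 equiv), PPTS (2 mol%), CH2Cl2, 0 °C; then MeOH, 0 °C, short contact; Et3N quench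
Reagents that add atoms: 2-methoxypropene, C=C(C)OC
Why: Acid-catalysed addition of both O–H groups to excess enol ether caps them quickly enough to forestall trioxepane formation, and the ordinary mixed ketal on C12 is then methanolysed much faster than the peroxyketal, whose peroxy oxygen supports ionisation poorly.

Step 22
Reactants: 34 peroxyketal alcohol
Product: 35 5-{[(3S)-3-[(2-methoxypropan-2-yl)peroxy]-3,7-dimethyloct-6-enyl]sulfanyl}-1-phenyl-1H-tetrazole
Conditions: 1-phenyl-1H-tetrazole-5-thiol, PPh3, DIAD, THF, 0 °C
Reagents that add atoms: 1-phenyl-1H-tetrazole-5-thiol, Sc1nnnn1-c1ccccc1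
Why: Mitsunobu thioetherification of the primary alcohol is fast at 0 °C, and a peroxide flanked by two fully substituted carbons is inert to PPh3 at that temperature.

Step 23
Reactants: 35 sulfide
Product: 36 the corresponding C12 1-phenyl-1H-tetrazol-5-yl sulfone (14S)
Conditions: Na2WO4·2H2O (10 mol%), 30% aq H2O2, MeOH, 0 °C to rt
Reagents that add atoms: hydrogen peroxide, OO
Why: Tungstate-catalysed oxidation with H2O2 near neutral pH oxidises sulfur much faster than an unactivated trisubstituted alkene and spares the acid-labile peroxyketal.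

Union and end game (steps 24–29)

Step 24
Reactants: 36 C12–C18 sulfone; 26 C11 aldehyde
Product: 38 (E)-C11=C12 alkene with the full C1–C18 skeleton (2S,3S,6R,10S,14S), via potassiated sulfone 37 (not isolated)
Conditions: KN(SiMe3)2 (1.05 equiv), THF, −78 °C, 20 min; then 26, −78 °C to rt
Reagents that add atoms: none
Why: Julia–Kocienski olefination with the pre-metallated sulfone forms C11=C12; addition at −78 °C outruns enolisation so C10 is kept, and a peroxyketal without alpha-hydrogen resists the base.

Step 25
Reactants: 38 diene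
Product: 39 C11–C12 saturated silyl ether peroxyketal (2S,3S,6R,10S,14R)
Conditions: 2-nitrobenzenesulfonylhydrazide (portions, monitored), Et3N, CH2Cl2, rt
Reagents that add atoms: none
Why: Diimide reduction discriminates by degree of substitution, so portionwise addition with monitoring should saturate the unhindered 1,2-disubstituted C11=C12 bond and leave the trisubstituted C17=C18 bond, while the amine keeps the medium non-acidic for the peroxyketal.

Step 26
Reactants: 39 silyl ether
Product: 40 C1 primary alcohol (2S,3S,6R,10S,14R)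
Conditions: n-Bu4NF–AcOH 1:1, THF, rt
Reagents that add atoms: none
Why: Fluoride-induced desilylation buffered with acetic acid frees the C1 hydroxyl without the basicity that could start Kornblum–DeLaMare cleavage at C3–H.

Step 27
Reactants: 40 primary alcohol
Product: 42 C1 carboxylic acid (2R,3S,6R,10S,14R), via aldehyde 41 (not isolated)
Conditions: TEMPO (20 mol%), PhI(OAc)2 (2.5 equiv), MeCN–pH 7 phosphate buffer, rt
Reagents that add atoms: water, O
Why: Oxoammonium-mediated oxidation in buffered aqueous acetonitrile carries the alcohol through the aldehyde hydrate to the acid under neutral conditions, which avoids epimerisation at C2 and beta-elimination of the ring peroxide and leaves the alkene alone.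

Step 28
Reactants: 42 carboxylic acid
Product: 43 methyl ester peroxyketal (2R,3S,6R,10S,14R)
Conditions: Me3SiCHN2, toluene–MeOH 4:1, 0 °C
Reagents that add atoms: (trimethylsilyl)diazomethane, C[Si](C)(C)C=[N+]=[N-]
Why: O-Methylation of a carboxylic acid with a diazoalkane needs neither base nor strong acid, so C2, both peroxide units and the ketal stay untouched.

Step 29
Reactants: 43 methyl ester peroxyketal
Product: 44 target CNP0381652.2 (2R,3S,6R,10R,14R)
Conditions: AcOH–THF–H2O 4:2:1, rt
Reagents that add atoms: none
Why: Mild aqueous acid hydrolyses the peroxyketal to the free tertiary hydroperoxide, while the dioxane, the ester and the alkene are stable.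

Compound list
1 | (S)-2-methylglycidol | C[C@]1(CO)CO1 | starting material
2 | allylmagnesium bromide | C=CC[Mg]Br | starting material
3 | (2R)-2-methylhex-5-ene-1,2-diol | C=CCC[C@@](C)(O)CO | intermediate
4 | (4R)-4-(but-3-enyl)-2,2,4-trimethyl-1,3-dioxolane | C=CCC[C@]1(C)COC(C)(C)O1 | intermediate
5 | secondary ozonide of 4 | O1COOC1CC[C@]2(C)COC(C)(C)O2 | intermediate
6 | 3-[(4R)-2,2,4-trimethyl-1,3-dioxolan-4-yl]propanal | O=CCC[C@]1(C)COC(C)(C)O1 | intermediate
7 | (E)-crotylboronic acid pinacol ester | C/C=C/CB1OC(C)(C)C(C)(C)O1 | starting material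
8 | pinacol borate ester of 9 | C=C[C@H](C)[C@H](OB1OC(C)(C)C(C)(C)O1)CC[C@]2(C)COC(C)(C)O2 | intermediate
9 | (3S,4R)-3-methyl-6-[(4R)-2,2,4-trimethyl-1,3-dioxolan-4-yl]hex-1-en-4-ol | C=C[C@H](C)[C@H](O)CC[C@]1(C)COC(C)(C)O1 | intermediate
10 | secondary ozonide of 9 | O1COOC1[C@H](C)[C@H](O)CC[C@]2(C)COC(C)(C)O2 | intermediate
11 | (2S,3R)-2-methyl-5-[(4R)-2,2,4-trimethyl-1,3-dioxolan-4-yl]pentane-1,3-diol | OC[C@H](C)[C@H](O)CC[C@]1(C)COC(C)(C)O1 | intermediate
12 | C1 tert-butyldiphenylsilyl ether of 11 | CC(C)(C)[Si](c1ccccc1)(c1ccccc1)OC[C@H](C)[C@H](O)CC[C@]1(C)COC(C)(C)O1 | intermediate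
13 | (2R,5R,6S)-7-(tert-butyldiphenylsilyloxy)-2,6-dimethylheptane-1,2,5-triol | CC(C)(C)[Si](c1ccccc1)(c1ccccc1)OC[C@H](C)[C@H](O)CC[C@@](C)(O)CO | intermediate
14 | C3,C7-bis-mesylate of 13 | CC(C)(C)[Si](c1ccccc1)(c1ccccc1)OC[C@H](C)[C@H](OS(C)(=O)=O)CC[C@@](C)(O)COS(C)(=O)=O | intermediate
15 | (3R)-mesylate (6R)-6,7-epoxide | CC(C)(C)[Si](c1ccccc1)(c1ccccc1)OC[C@H](C)[C@H](OS(C)(=O)=O)CC[C@]1(C)CO1 | intermediate
16 | (3S)-hydroperoxide (6R)-6,7-epoxide, key-step precursor | CC(C)(C)[Si](c1ccccc1)(c1ccccc1)OC[C@H](C)[C@@H](OO)CC[C@]1(C)CO1 | intermediate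
17 | 6-(hydroxymethyl)-6-methyl-1,2-dioxane, key-step product | CC(C)(C)[Si](c1ccccc1)(c1ccccc1)OC[C@H](C)[C@@H]1CC[C@@](C)(CO)OO1 | intermediate
18 | dioxane C7 aldehyde | CC(C)(C)[Si](c1ccccc1)(c1ccccc1)OC[C@H](C)[C@@H]1CC[C@@](C)(C=O)OO1 | intermediate
19 | (S)-alpha-methyl-gamma-butyrolactone | C[C@H]1CCOC1=O | starting material
20 | (2S)-4-hydroxy-N-methoxy-N,2-dimethylbutanamide | OCC[C@H](C)C(=O)N(C)OC | intermediate
21 | linker tetrazolyl sulfide | CON(C)C(=O)[C@@H](C)CCSc1nnnn1-c1ccccc1 | intermediate
22 | linker tetrazolyl sulfone | CON(C)C(=O)[C@@H](C)CCS(=O)(=O)c1nnnn1-c1ccccc1 | intermediate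
23 | potassiated sulfone from 22 | [K+].CON(C)C(=O)[C@@H](C)C[CH-]S(=O)(=O)c1nnnn1-c1ccccc1 | intermediate
24 | (E)-C7=C8 alkene Weinreb amide | CC(C)(C)[Si](c1ccccc1)(c1ccccc1)OC[C@H](C)[C@@H]1CC[C@@](C)(/C=C/C[C@H](C)C(=O)N(C)OC)OO1 | intermediate
25 | saturated C1–C11 Weinreb amide | CC(C)(C)[Si](c1ccccc1)(c1ccccc1)OC[C@H](C)[C@@H]1CC[C@@](C)(CCC[C@H](C)C(=O)N(C)OC)OO1 | intermediate
26 | C11 aldehyde | CC(C)(C)[Si](c1ccccc1)(c1ccccc1)OC[C@H](C)[C@@H]1CC[C@@](C)(CCC[C@H](C)C=O)OO1 | intermediate
27 | (R)-linalool | C=C[C@@](C)(CCC=C(C)C)O | starting material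
28 | B-alkyl-9-BBN adduct of 27 | C(C[C@@](C)(CCC=C(C)C)O)B1C2CCCC1CCC2 | intermediate
29 | (3R)-3,7-dimethyloct-6-ene-1,3-diol | OCC[C@@](C)(CCC=C(C)C)O | intermediate
30 | primary tosylate of 29 | Cc1ccc(cc1)S(=O)(=O)OCC[C@@](C)(CCC=C(C)C)O | intermediate
31 | (2R)-2-methyl-2-(4-methylpent-3-enyl)oxetane | C[C@@]1(CCC=C(C)C)CCO1 | intermediate
32 | (3S)-3-hydroperoxy-3,7-dimethyloct-6-en-1-ol | OCC[C@](C)(CCC=C(C)C)OO | intermediate
33 | bis(2-methoxypropan-2-yl) derivative of 32 | COC(C)(C)OCC[C@](C)(CCC=C(C)C)OOC(C)(C)OC | intermediate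
34 | (3S)-3-[(2-methoxypropan-2-yl)peroxy]-3,7-dimethyloct-6-en-1-ol | OCC[C@](C)(CCC=C(C)C)OOC(C)(C)OC | intermediate
35 | C12 tetrazolyl sulfide | C(C[C@](C)(CCC=C(C)C)OOC(C)(C)OC)Sc1nnnn1-c1ccccc1 | intermediate
36 | C12 tetrazolyl sulfone | C(C[C@](C)(CCC=C(C)C)OOC(C)(C)OC)S(=O)(=O)c1nnnn1-c1ccccc1 | intermediate
37 | potassiated sulfone from 36 | [K+].[CH-](C[C@](C)(CCC=C(C)C)OOC(C)(C)OC)S(=O)(=O)c1nnnn1-c1ccccc1 | intermediate
38 | (E)-C11=C12 alkene, full skeleton | CC(C)(C)[Si](c1ccccc1)(c1ccccc1)OC[C@H](C)[C@@H]1CC[C@@](C)(CCC[C@H](C)/C=C/C[C@](C)(CCC=C(C)C)OOC(C)(C)OC)OO1 | intermediate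
39 | saturated silyl ether peroxyketal | CC(C)(C)[Si](c1ccccc1)(c1ccccc1)OC[C@H](C)[C@@H]1CC[C@@](C)(CCC[C@H](C)CCC[C@](C)(CCC=C(C)C)OOC(C)(C)OC)OO1 | intermediate
40 | C1 alcohol peroxyketal | OC[C@H](C)[C@@H]1CC[C@@](C)(CCC[C@H](C)CCC[C@](C)(CCC=C(C)C)OOC(C)(C)OC)OO1 | intermediate
41 | C1 aldehyde peroxyketal | O=C[C@H](C)[C@@H]1CC[C@@](C)(CCC[C@H](C)CCC[C@](C)(CCC=C(C)C)OOC(C)(C)OC)OO1 | intermediate
42 | C1 acid peroxyketal | OC(=O)[C@H](C)[C@@H]1CC[C@@](C)(CCC[C@H](C)CCC[C@](C)(CCC=C(C)C)OOC(C)(C)OC)OO1 | intermediate
43 | methyl ester peroxyketal | COC(=O)[C@H](C)[C@@H]1CC[C@@](C)(CCC[C@H](C)CCC[C@](C)(CCC=C(C)C)OOC(C)(C)OC)OO1 | intermediate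
44 | CNP0381652.2 | COC(=O)[C@H](C)[C@@H]1CC[C@@](C)(CCC[C@H](C)CCC[C@](C)(CCC=C(C)C)OO)OO1 | target

Total step count: 29. Longest linear sequence: 20 steps (1–11, 15–17, 24–29).

Steps most likely to fail

**Step 9.** Substitution at the beta-branched secondary carbon C3 may be slower than three competing processes:
- elimination;
- attack of hydroperoxide anion on the epoxide CH2;
- base-induced closure of the product peroxy anion in the endo sense.

The fallback sets out from 15 and comes back at 16. It replaces hydrogen peroxide with its mono-protected form. Mesylate 15 is treated with 2-methoxyprop-2-yl hydroperoxide and CsOH·H2O in DMF at 0 °C. This is an alkylation of a hydroperoxide that again inverts C3, and it gives the peroxyketal epoxide F1. F1 has no acidic O–H, so it cannot be alkylated a second time or cyclise under base, and it can be purified. Brief treatment with PPTS in aqueous THF at 0 °C then strips the ketal and delivers 16 just before the key step.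

**Step 10.** Over-ionisation of the activated epoxide may loosen the C6–O bond towards a cation. That would bring erosion of configuration at C6, hydride shift, or endo closure. The fallback sets out from 15 and comes back at 17, and it exchanges the roles of the two carbons. Epoxide 15 is perhydrolysed with ethereal H2O2 and catalytic H3PMo12O40. This intermolecular opening at the tertiary carbon with inversion gives the 6-hydroperoxy-7-ol mesylate F2. Cs2CO3 in DMF at 0 °C then lets the tertiary peroxy anion displace the C3 mesylate (6-exo-tet, inversion at C3). Both centres are inverted exactly as in the main route, so the product is 17.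

**Step 21.** The two-stage protection may lose selectivity. Two processes could cause this:
- the peroxyketal may be methanolysed along with the C12 ketal;
- the freed hydroxyl may close onto the peroxyketal to give a seven-membered ring.

The fallback sets out from 32 and comes back at 34, and it differentiates the two groups by acylation instead of ketal lability. Immobilised Candida antarctica lipase B with vinyl acetate in t-BuOMe acetylates only the primary hydroxyl and gives the hydroperoxy acetate F3. 2-Methoxypropene with catalytic PPTS then caps the only remaining acidic group and gives the peroxyketal acetate F4. K2CO3 in MeOH removes the acetate under conditions to which the peroxyketal is inert.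

Further compounds
F1 | step 9 | (3S)-(2-methoxypropan-2-yl)peroxy (6R)-6,7-epoxide | CC(C)(C)[Si](c1ccccc1)(c1ccccc1)OC[C@H](C)[C@@H](OOC(C)(C)OC)CC[C@]1(C)CO1
F2 | step 10 | 6-hydroperoxy-7-ol (3R)-mesylate | CC(C)(C)[Si](c1ccccc1)(c1ccccc1)OC[C@H](C)[C@H](OS(C)(=O)=O)CC[C@@](C)(CO)OO
F3 | step 21 | (3S)-3-hydroperoxy-3,7-dimethyloct-6-enyl acetate | CC(=O)OCC[C@](C)(CCC=C(C)C)OO
F4 | step 21 | (3S)-3-[(2-methoxypropan-2-yl)peroxy]-3,7-dimethyloct-6-enyl acetate | CC(=O)OCC[C@](C)(CCC=C(C)C)OOC(C)(C)OC
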